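**Retrosynthetic overview**
1. Numbering: furan C1–C4 (attached at C3), C5 ketone, C6, C7, C8 (methyl C9), C10, C11, C12, C13 (methyl C14), C15–C17, C18 (methyl C19), C20, tetronic acid ring O–C21–C22(OH)=C23(methyl C25)–C24(=O).
2. The tetronic acid is the only ring that is built, and it is closed last: C22–C23 by Dieckmann closure of the (E)-enol propanoate 21, which comes from keto aldehyde 19 and phosphonate 15 by a Still–Gennari-type olefination that fixes the E C20=C21 bond.
3. C11–C12 is made by one-pot Zr-catalysed methylalumination of terminal alkyne 12 and Pd-catalysed allylation of the alkenylalane with allylic acetate 6. This one operation adds C14, sets the 12E olefin and unites the halves; C20 and C5 travel as alcohols (aluminium alkoxides) and are oxidised together afterwards.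
4. Enabling feature: the skipped diene C13(C14)=C12H–C11H2–C10H=C8(C9). The vinylic C12–H beside the methyl-bearing C13 is the retron of syn-methylmetalation of an alkyne C12≡C13, and C11 is the primary end of an (E)-3,3-disubstituted allyl unit that geranyl acetate supplies with its geometry in place.
5. Fragments: 12 from (R)-3-bromo-2-methylpropan-1-ol (C18 from the chiral pool); 6 from geranyl acetate and 3-bromofuran (the furan ring is purchased).

Key step: step 8

Remark: the SMILES is read as 18S, 8E, 12E and E at C20=C21 (side chain on the side of C22, opposite the ring oxygen); the carbinol carbon C5 of 6, 17 and 18 is formed without control and both epimers are used, because step 9 oxidises it.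

**Route**

Step 1
Reactants: 1 geranyl acetate
Product: 2 (2E)-5-(3,3-dimethyloxiran-2-yl)-3-methylpent-2-en-1-yl acetate (6,7-epoxygeranyl acetate; racemic)
Conditions: mCPBA (1.05 equiv), NaHCO3, CH2Cl2, 0 °C
Reagents that add atoms: 3-chloroperbenzoic acid (mCPBA), OOC(=O)c1cccc(Cl)c1
Why: Prilezhaev epoxidation should take place only at the distal trisubstituted olefin, because the C2=C3 olefin is deactivated by the allylic acetoxy group; the epoxide stereocentre is of no consequence since both epoxide carbons are cleaved apart in step 2.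

Step 2
Reactants: 2 6,7-epoxygeranyl acetate
Product: 3 (2E)-3-methyl-6-oxohex-2-en-1-yl acetate
Conditions: H5IO6 (1.2 equiv), THF–Et2O, 0 °C
Reagents that add atoms: none
Why: Periodic acid should hydrolyse the epoxide in situ (water attacks the tertiary carbon, so its oxygen leaves with the acetone) and cleave the glycol (Malaprade-type glycol cleavage) to the aldehyde without touching the (E)-allylic acetate.

Step 3
Reactants: 3 (2E)-3-methyl-6-oxohex-2-en-1-yl acetate; 4 3-bromofuran
Product: 6 (2E)-6-(furan-3-yl)-6-hydroxy-3-methylhex-2-en-1-yl acetate (racemic), via 3-furyllithium 5 (not isolated)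
Conditions: 4, n-BuLi (1.05 equiv), THF, −78 °C, 20 min; then 3, −78 °C; aq. NH4Cl
Reagents that add atoms: none
Why: Bromine–lithium exchange gives 3-furyllithium, which is kept at −78 °C to avoid isomerisation to the 2-lithio isomer and should add to the aldehyde (1,2-addition of an organolithium) far faster than to the acetate; the carbinol centre is formed without control and is erased by oxidation in step 9.

Step 4
Reactants: 7 (R)-3-bromo-2-methylpropan-1-ol; 8 4-bromo-1-(trimethylsilyl)but-1-yne
Product: 11 (S)-2-methyl-7-(trimethylsilyl)hept-6-yn-1-ol, via Grignard reagent 9 (not isolated), via chloromagnesium alkoxide 10 (not isolated)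
Conditions: 8, Mg, THF, rt (gives 9, 1.5 equiv); 7, MeMgCl (1.0 equiv), THF, −30 °C (gives 10); combine, Li2CuCl4 (5 mol %), THF, −30 → 0 °C; aq. NH4Cl
Reagents that add atoms: none
Why: Copper-catalysed sp3–sp3 cross-coupling of a primary alkyl bromide with a Grignard reagent (Kochi-type coupling) should join the two pieces while the hydroxyl is masked in the flask as its magnesium alkoxide; the C18 stereocentre comes from the chiral pool and is not involved (the descriptor changes from R to S only because the CIP priorities change).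

Step 5
Reactants: 11 (S)-2-methyl-7-(trimethylsilyl)hept-6-yn-1-ol
Product: 12 (S)-2-methylhept-6-yn-1-ol
Conditions: K2CO3 (0.3 equiv), MeOH, rt
Reagents that add atoms: none
Why: Base-catalysed methanolysis of the alkynyl C–Si bond (protodesilylation) should free the terminal alkyne required for carbometalation without affecting the stereocentre.

Step 6
Reactants: 13 methyl 2-[bis(2,2,2-trifluoroethoxy)phosphoryl]acetate
Product: 14 methyl 2-[bis(2,2,2-trifluoroethoxy)phosphoryl]-2-diazoacetate
Conditions: p-ABSA (1.2 equiv), DBU (1.3 equiv), MeCN, 0 °C → rt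
Reagents that add atoms: 4-acetamidobenzenesulfonyl azide (p-ABSA), CC(=O)Nc1ccc(cc1)S(=O)(=O)N=[N+]=[N-]
Why: Regitz diazo transfer to the doubly activated methylene group of the phosphonoacetate should give the diazo compound under mild amine-base conditions.

Step 7
Reactants: 14 methyl 2-[bis(2,2,2-trifluoroethoxy)phosphoryl]-2-diazoacetate
Product: 15 methyl 2-[bis(2,2,2-trifluoroethoxy)phosphoryl]-2-(propanoyloxy)acetate
Conditions: Rh2(OAc)4 (1 mol %), EtCO2H (2 equiv), toluene, 80 °C
Reagents that add atoms: propanoic acid, CCC(=O)O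
Why: Rhodium(II)-carbenoid O–H insertion into a carboxylic acid is the established way to place an acyloxy group on the α-carbon of a phosphonoacetate and should proceed cleanly because no C=C or reactive C–H bond is present.

Step 8
Reactants: 12 (S)-2-methylhept-6-yn-1-ol; 6 (2E)-6-(furan-3-yl)-6-hydroxy-3-methylhex-2-en-1-yl acetate
Product: 18 (2S,6E,9E)-13-(furan-3-yl)-2,6,10-trimethyltrideca-6,9-diene-1,13-diol (both C13 epimers), via alkenylalane 16 (not isolated), via aluminium alkoxide 17 (not isolated)
Conditions: 12, Me3Al (3.0 equiv), Cp2ZrCl2 (0.25 equiv), CH2Cl2, 0 °C → rt, 16 h (gives 16); 6, Me3Al (1.0 equiv), THF, 0 °C (gives 17); combine, Pd(PPh3)4 (5 mol %), THF, rt; aq. Rochelle salt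
Reagents that add atoms: trimethylaluminium, C[Al](C)C
Why: The hydroxyl of 12 is first capped as its dimethylaluminium alkoxide, then Zr-catalysed methylalumination (Negishi carboalumination) adds CH3–Al syn across the terminal alkyne C12≡C13 with methyl on the internal carbon C13 and aluminium on C12, giving the (E)-alkenylalane 16. Pd(0) ionises the primary allylic acetate of 17 (assisted by the aluminium Lewis acid) to an η3-allylpalladium species, the alkenyl group passes from aluminium to palladium, and reductive elimination at the unhindered primary terminus C11 forms the C11–C12 bond. The closest known reaction type is the one-pot carboalumination/Pd-catalysed allylation of alkenylalanes with geranyl-type allylic chlorides and acetates to give 1,4-dienes. No ring is closed and no stereocentre is formed; C18 is a spectator three carbons away from the alkyne. The 12E geometry follows from syn-carbometalation and retention in transmetalation and reductive elimination, and the 8E geometry from retention in the allyl unit, because syn–anti exchange would need an η1-allyl at the tertiary carbon C8 and is slower than coupling. The step needs methyl delivery to C13 (secured by the terminal alkyne), attack at C11 and not C8 (steric bias of the 3,3-disubstituted allyl), alkenyl rather than methyl transfer (sp2 groups transfer faster) and tolerance of both oxygens (carried as aluminium alkoxides, too weakly nucleophilic to capture the π-allyl).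

Step 9
Reactants: 18 (2S,6E,9E)-13-(furan-3-yl)-2,6,10-trimethyltrideca-6,9-diene-1,13-diol
Product: 19 (2S,6E,9E)-13-(furan-3-yl)-2,6,10-trimethyl-13-oxotrideca-6,9-dienal
Conditions: Dess–Martin periodinane (3 equiv), NaHCO3, CH2Cl2, 0 °C → rt; aq. Na2S2O3/NaHCO3; used crude
Reagents that add atoms: none
Why: Dess–Martin oxidation should convert the primary alcohol to the aldehyde and the furyl carbinol to the ketone in the same operation, and its buffered, non-basic conditions should leave the α-methyl stereocentre C18, the furan and the skipped diene intact.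

Step 10
Reactants: 19 (2S,6E,9E)-13-(furan-3-yl)-2,6,10-trimethyl-13-oxotrideca-6,9-dienal; 15 methyl 2-[bis(2,2,2-trifluoroethoxy)phosphoryl]-2-(propanoyloxy)acetate
Product: 21 methyl (2E,4S,8E,11E)-15-(furan-3-yl)-4,8,12-trimethyl-15-oxo-2-(propanoyloxy)pentadeca-2,8,11-trienoate, via potassium phosphonate carbanion 20 (not isolated)
Conditions: 15 (1.2 equiv), KHMDS (1.15 equiv), 18-crown-6 (3 equiv), THF, −78 °C; then 19, −78 °C; aq. NH4Cl
Reagents that add atoms: none
Why: Still–Gennari-type Horner–Wadsworth–Emmons olefination: the trifluoroethyl phosphonate with a crown-ether-separated potassium counter-ion should make the addition irreversible, so the kinetic adduct collapses to the alkene with the C18 residue cis to the ester carbon (E by CIP, because the acyloxy oxygen outranks the ester carbon), while the aldehyde reacts in preference to the ketone and the weakly basic stabilised carbanion should not epimerise C18.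

Step 11
Reactants: 21 methyl (2E,4S,8E,11E)-15-(furan-3-yl)-4,8,12-trimethyl-15-oxo-2-(propanoyloxy)pentadeca-2,8,11-trienoate
Product: 23 (5E)-5-[(2S,6E,9E)-13-(furan-3-yl)-2,6,10-trimethyl-13-oxotrideca-6,9-dien-1-ylidene]-4-hydroxy-3-methylfuran-2(5H)-one (CNP0018619.1), via dilithium salt 22 (not isolated)
Conditions: LiHMDS (3.2 equiv), THF, −78 → −30 °C; then cold 0.5 M HCl to pH 3; isolation with exclusion of light
Reagents that add atoms: none
Why: Dieckmann (intramolecular Claisen) condensation: once the ketone is stored as its lithium enolate, the propanoate enolate should close 5-exo-trig onto the methyl ester to form the C22–C23 bond and expel methoxide, the C20=C21 geometry being carried over unchanged from 21 because that bond takes no part, and allylic 1,3-strain holding the C18–H bond in the alkene plane should disfavour γ-deprotonation.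

**Compound list**
1 | geranyl acetate | CC(=O)OC/C=C(\C)CCC=C(C)C | starting material
2 | (2E)-5-(3,3-dimethyloxiran-2-yl)-3-methylpent-2-en-1-yl acetate (racemic) | CC(=O)OC/C=C(\C)CCC1OC1(C)C | intermediate
3 | (2E)-3-methyl-6-oxohex-2-en-1-yl acetate | CC(=O)OC/C=C(\C)CCC=O | intermediate
4 | 3-bromofuran | Brc1ccoc1 | starting material
5 | 3-furyllithium | [Li]c1ccoc1 | intermediate
6 | (2E)-6-(furan-3-yl)-6-hydroxy-3-methylhex-2-en-1-yl acetate (racemic) | CC(=O)OC/C=C(\C)CCC(O)c1ccoc1 | intermediate
7 | (R)-3-bromo-2-methylpropan-1-ol | OC[C@@H](C)CBr | starting material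
8 | 4-bromo-1-(trimethylsilyl)but-1-yne | C[Si](C)(C)C#CCCBr | starting material
9 | [4-(trimethylsilyl)but-3-yn-1-yl]magnesium bromide | C[Si](C)(C)C#CCC[Mg]Br | intermediate
10 | chloromagnesium (R)-3-bromo-2-methylpropan-1-olate | Cl[Mg]OC[C@@H](C)CBr | intermediate
11 | (S)-2-methyl-7-(trimethylsilyl)hept-6-yn-1-ol | OC[C@@H](C)CCCC#C[Si](C)(C)C | intermediate
12 | (S)-2-methylhept-6-yn-1-ol | OC[C@@H](C)CCCC#C | intermediate
13 | methyl 2-[bis(2,2,2-trifluoroethoxy)phosphoryl]acetate | COC(=O)CP(=O)(OCC(F)(F)F)OCC(F)(F)F | starting material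
14 | methyl 2-[bis(2,2,2-trifluoroethoxy)phosphoryl]-2-diazoacetate | COC(=O)C(=[N+]=[N-])P(=O)(OCC(F)(F)F)OCC(F)(F)F | intermediate
15 | methyl 2-[bis(2,2,2-trifluoroethoxy)phosphoryl]-2-(propanoyloxy)acetate | CCC(=O)OC(C(=O)OC)P(=O)(OCC(F)(F)F)OCC(F)(F)F | intermediate
16 | dimethylaluminium (2S,6E)-7-(dimethylalumanyl)-2,6-dimethylhept-6-en-1-olate | C[Al](C)OC[C@@H](C)CCC/C(C)=C/[Al](C)C | intermediate
17 | dimethylaluminium alkoxide of 6 | CC(=O)OC/C=C(\C)CCC(O[Al](C)C)c1ccoc1 | intermediate
18 | (2S,6E,9E)-13-(furan-3-yl)-2,6,10-trimethyltrideca-6,9-diene-1,13-diol (both C13 epimers) | OC[C@@H](C)CCC/C(C)=C/C/C=C(\C)CCC(O)c1ccoc1 | intermediate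
19 | (2S,6E,9E)-13-(furan-3-yl)-2,6,10-trimethyl-13-oxotrideca-6,9-dienal | O=C[C@@H](C)CCC/C(C)=C/C/C=C(\C)CCC(=O)c1ccoc1 | intermediate
20 | potassium salt (carbanion) of 15 | [K+].CCC(=O)O[C-](C(=O)OC)P(=O)(OCC(F)(F)F)OCC(F)(F)F | intermediate
21 | methyl (2E,4S,8E,11E)-15-(furan-3-yl)-4,8,12-trimethyl-15-oxo-2-(propanoyloxy)pentadeca-2,8,11-trienoate | COC(=O)/C(OC(=O)CC)=C\[C@@H](C)CCC/C(C)=C/C/C=C(\C)CCC(=O)c1ccoc1 | intermediate
22 | dilithium salt of 23 (tetronate/ketone enolate) | [Li+].[Li+].CC1=C([O-])/C(=C\[C@@H](C)CCC/C(C)=C/C/C=C(\C)CC=C([O-])c2ccoc2)OC1=O | intermediate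
23 | (5E)-5-[(2S,6E,9E)-13-(furan-3-yl)-2,6,10-trimethyl-13-oxotrideca-6,9-dien-1-ylidene]-4-hydroxy-3-methylfuran-2(5H)-one | CC1=C(O)/C(=C\[C@@H](C)CCC/C(C)=C/C/C=C(\C)CCC(=O)c2ccoc2)OC1=O | target

**Step count**
Total: 11 steps. Longest linear sequence: 7 steps (1, 2, 3, 8, 9, 10, 11 from geranyl acetate).

**Steps most likely to fail**

Step 11. The ring closure may be overtaken by intermolecular acyl transfer from the enol ester to the ketone enolate, or by γ-deprotonation at C18 with loss of the C18 configuration and of the enol geometry; the product may also isomerise from E to Z during isolation. The fallback postpones the ketone: it sets out from diol 18 and comes back at 23. Silylation of 18 (TESCl, imidazole, DMF) should give the bis(triethylsilyl) ether F8. Swern oxidation, which cleaves and oxidises only the primary TES ether, should give (2S,6E,9E)-13-(furan-3-yl)-2,6,10-trimethyl-13-(triethylsilyloxy)trideca-6,9-dienal F9. Olefination with 15 under the conditions of step 10 should give the silylated (E)-enol propanoate F10. Dieckmann closure (LiHMDS, 2.2 equiv, THF, −78 °C), now free of any ketone enolate, should give the silylated tetronic acid F11. Methanolysis (PPTS, MeOH) should give the C5 carbinol tetronic acid F12, and oxidation of the furyl carbinol (Dess–Martin periodinane or activated MnO2) returns to 23.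

Step 10. Kinetic control in the olefination may erode (equilibration of the adducts toward the more stable Z-enol ester), and the α-methyl aldehyde may epimerise under base. The fallback gives up direct E-control and sets the geometry photochemically: it sets out from keto aldehyde 19 and comes back at 23. Vinylogous aldol addition of 5-lithio-4-methoxy-3-methylfuran-2(5H)-one F3 (from the furanone and LDA, THF, −78 °C) to the aldehyde should give the carbinol adduct F4. Mesylation (MsCl, Et3N) should give the mesylate F5, and elimination with DBU the O-methyl (20Z)-ylidene tetronate F6. Nucleophilic O-demethylation (n-PrSLi, HMPA) should give the (20Z)-tetronic acid F7. Long-wavelength irradiation of F7 should establish a Z/E photostationary mixture from which 23 is separated by reverse-phase HPLC, the Z isomer being recycled.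

Step 8. Carbometalation may be incomplete in the presence of the aluminium alkoxide, the alkenyl–aluminium bond may be protonolysed when the second fragment is added, and slow transmetalation may let the π-allyl intermediate lose its geometry or be trapped internally by the C5 oxygen. The fallback replaces the one-pot alane coupling by a stepwise route through an isolable, proton-tolerant alkenyl boronate: it sets out from alkynol 12 and comes back at 18. The same methylalumination, quenched with iodine instead of the allyl partner, should give (2S,6E)-7-iodo-2,6-dimethylhept-6-en-1-ol F1. Miyaura borylation (B2pin2, PdCl2(dppf), KOPh, toluene, 50 °C) should give the pinacol alkenylboronate F2. Suzuki–Miyaura allyl–alkenyl coupling of F2 with allylic acetate 6 (Pd(PPh3)4, CsF, THF, 60 °C) then gives 18.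

**Further compounds**
F1 | step 8 | (2S,6E)-7-iodo-2,6-dimethylhept-6-en-1-ol | OC[C@@H](C)CCC/C(C)=C/I
F2 | step 8 | (2S,6E)-2,6-dimethyl-7-(4,4,5,5-tetramethyl-1,3,2-dioxaborolan-2-yl)hept-6-en-1-ol | OC[C@@H](C)CCC/C(C)=C/B1OC(C)(C)C(C)(C)O1
F3 | step 10 | 5-lithio-4-methoxy-3-methylfuran-2(5H)-one | [Li]C1OC(=O)C(C)=C1OC
F4 | step 10 | 5-[(2S,6E,9E)-13-(furan-3-yl)-1-hydroxy-2,6,10-trimethyl-13-oxotrideca-6,9-dien-1-yl]-4-methoxy-3-methylfuran-2(5H)-one | COC1=C(C)C(=O)OC1C(O)[C@@H](C)CCC/C(C)=C/C/C=C(\C)CCC(=O)c2ccoc2
F5 | step 10 | methanesulfonate of F4 | COC1=C(C)C(=O)OC1C(OS(C)(=O)=O)[C@@H](C)CCC/C(C)=C/C/C=C(\C)CCC(=O)c2ccoc2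
F6 | step 10 | (5Z)-5-[(2S,6E,9E)-13-(furan-3-yl)-2,6,10-trimethyl-13-oxotrideca-6,9-dien-1-ylidene]-4-methoxy-3-methylfuran-2(5H)-one | CC1=C(OC)/C(=C/[C@@H](C)CCC/C(C)=C/C/C=C(\C)CCC(=O)c2ccoc2)OC1=O
F7 | step 10 | (5Z)-5-[(2S,6E,9E)-13-(furan-3-yl)-2,6,10-trimethyl-13-oxotrideca-6,9-dien-1-ylidene]-4-hydroxy-3-methylfuran-2(5H)-one | CC1=C(O)/C(=C/[C@@H](C)CCC/C(C)=C/C/C=C(\C)CCC(=O)c2ccoc2)OC1=O
F8 | step 11 | bis(triethylsilyl) ether of 18 | CC[Si](CC)(CC)OC[C@@H](C)CCC/C(C)=C/C/C=C(\C)CCC(O[Si](CC)(CC)CC)c1ccoc1
F9 | step 11 | (2S,6E,9E)-13-(furan-3-yl)-2,6,10-trimethyl-13-(triethylsilyloxy)trideca-6,9-dienal | O=C[C@@H](C)CCC/C(C)=C/C/C=C(\C)CCC(O[Si](CC)(CC)CC)c1ccoc1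
F10 | step 11 | methyl (2E,4S,8E,11E)-15-(furan-3-yl)-4,8,12-trimethyl-2-(propanoyloxy)-15-(triethylsilyloxy)pentadeca-2,8,11-trienoate | COC(=O)/C(OC(=O)CC)=C\[C@@H](C)CCC/C(C)=C/C/C=C(\C)CCC(O[Si](CC)(CC)CC)c1ccoc1
F11 | step 11 | (5E)-5-[(2S,6E,9E)-13-(furan-3-yl)-2,6,10-trimethyl-13-(triethylsilyloxy)trideca-6,9-dien-1-ylidene]-4-hydroxy-3-methylfuran-2(5H)-one | CC1=C(O)/C(=C\[C@@H](C)CCC/C(C)=C/C/C=C(\C)CCC(O[Si](CC)(CC)CC)c2ccoc2)OC1=O
F12 | step 11 | (5E)-5-[(2S,6E,9E)-13-(furan-3-yl)-13-hydroxy-2,6,10-trimethyltrideca-6,9-dien-1-ylidene]-4-hydroxy-3-methylfuran-2(5H)-one | CC1=C(O)/C(=C\[C@@H](C)CCC/C(C)=C/C/C=C(\C)CCC(O)c2ccoc2)OC1=O
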